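All runs were computed for substances that don't exist.

Per hour is the unit in which two chemists argue over these flasks, all read at 4.0 h.

| flask | D | J | remark | time |
|---|---|---|---|---|
| midnight | 0.067 M | 0.144 M | run made earlier |  |
| autumn | 0.34 M | 0.144 M | run made earlier |  |
| spring | 0.12 M | 0.13 M | run made earlier |  |
| cedar | 0.40 M | 0.0800 M |  | 4.0 h |
| larch | 0.080 M | 0.100 M |  | 4.0 h |
| oak | 0.25 M | 0.0500 M |  | 4.0 h |
| alder | 0.25 M | 0.200 M |  | 4.0 h |
| elm | 0.12 M | 0.144 M |  | 4.0 h |

| run | time / h | G / % | Z / % |
|---|---|---|---|
| midnight | 0.250 | 9.8 | 0.9 |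
| midnight | 0.500 | 16.6 | 3.8 |
| midnight | 1.33 | 25.4 | 14.8 |
| midnight | 3.00 | 23.5 | 32.3 |
| autumn | 0.667 | 14.5 | 2.6 |
| autumn | 1.33 | 15.3 | 5.1 |
| autumn | 2.00 | 14.3 | 5.7 |
| autumn | 3.00 | 11.4 | 6.0 |
| spring | 0.667 | 17.6 | 4.4 |
| spring | 1.33 | 21.8 | 9.8 |
| spring | 2.00 | 24.0 | 14.4 |
| spring | 3.00 | 20.7 | 18.9 |

(standard deviation of a reading: 0.3 percentage points)

* all flasks from highest to lowest share of G in all that became G or Z or Q, at 4.0 h (cedar / larch / oak / alder / elm)
* the share of G in all that became G or Z or Q of the flask you put first, at 4.0 h
* the share of G in all that became G or Z or Q of the flask you put last, at 4.0 h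



Both start from the autumn run. Between 2.00 h and 3.00 h its Z barely moves, from 5.7% to 6.0%, while G falls from 14.3% to 11.4%. As a rate that reads 0.227 h⁻¹: the fade rate, the fraction of G lost per hour at autumn's charge of J.

The first chemist takes this as a fixed clock, the same whatever the charge, and the runs give little to test it on, with J charges of 0.144 M, 0.144 M and 0.13 M. On her clock G keeps a fraction of 40.4% at the time asked, and Z pulls each flask below that lid.

The second chemist points to the earlier stretch of the same run, from 1.33 h to 2.00 h, where G lost only 0.101 h⁻¹, less than later. She answers that G was still forming then. He suspects a partner left behind as J reacts, which would make the loss of G pseudo-first-order, with a rate that scales with the J charged.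

I reckon with his view and join the two ends. At the start the share of G is whole, and late the fade rate applies, scaled by the J charge as a fraction of autumn's, so one exponential connects them. The charge of D does not enter this reckoning. The kept fractions are then 73.0% for oak, 60.4% for cedar, 53.3% for larch, 40.4% for elm and 28.4% for alder. Z is left out of these, so I expect the shares to stand lower, in this order.

The forecast is her number: oak > cedar > larch > alder > elm, with 35% first and 22% last, on the ground that G falls “even without J, in all runs and largely independent of D”.

The simulation gives oak > cedar > larch > elm > alder, with oak at 64.7%, cedar at 51.0%, larch at 41.8%, elm at 30.3% and alder at 21.5%. The order is his. Her lid of 40.4% does stand above the shares of elm and alder, the two flasks charged with 0.144 M of J or more, but it stands below the shares of oak, cedar and larch.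

    D + J → G + E (k = 0.0560 M⁻¹ min⁻¹)
    J ⇌ L (K = 0.430, k = 0.00190 min⁻¹)
    G + E → Q (k = 0.0440 M⁻¹ min⁻¹)
    J + G → Z + E (k = 0.0620 M⁻¹ min⁻¹)
    J + X → Z + E (k = 0.120 M⁻¹ min⁻¹)
    D + J → X + E (k = 0.0210 M⁻¹ min⁻¹)

At 4.00 h alder holds E at 0.133 M and oak at 0.0392 M, so the half-life of G by G + E → Q is 1.97 h in alder and 6.69 h in oak. Against the 4.0 h of reading, alder's is shorter and oak's longer, and alder holds G at 10.4% with Q at 20.5%, oak G at 8.56% with Q at 3.13%. Alder's kept fraction of 28.4% stood above its 21.5%. The neighbour of alder with 0.10 M of D has the same J charge, hence the same kept fraction, and its share is 19.0%.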